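**Retrosynthetic overview**

1. Feature: in the oxan-4-one ring (O1, C2, C3, C4=O, C5, C6), C2 is bonded to O1 and to the guaiacyl ring, para to that ring's 4-oxygen. In an open-chain guaiacylmethyl ether of the C6 carbinol, the C2–H bond can therefore be removed as hydride to give an oxocarbenium ion O1=C2.
2. Key disconnection C2–C3: the oxocarbenium ion is trapped by a C3=C4 enol acetate; this closes the only ring, last, and sets C2 cis to C6.
3. The enol acetate comes from a terminal alkyne (Markovnikov AcOH addition); the O1–C2 ether comes from the homopropargylic C6 alcohol and a benzylic trichloroacetimidate made from O-benzylvanillin.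
4. The C5–C6 bond comes from Felkin-controlled propargylation of an α-silyloxy aldehyde; C7 comes from L-tyrosine by deamination with retention.
5. End game: desilylation, then hydrogenolysis of the benzyl ether.

Key step: step 10

Remark: 4-benzyloxy-3-methoxybenzaldehyde and allenyltributylstannane are taken as purchased materials. TBS = tert-butyldimethylsilyl. The labels O1, C2–C6 (ring), C7 (carbinol) and C8 (benzylic CH2) of the target are used for the corresponding atoms throughout.

**Route**

Step 1
Reactants: 1 L-tyrosine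
Product: 4 (S)-2-hydroxy-3-(4-hydroxyphenyl)propanoic acid, via diazonium carboxylate 2 (not isolated), via α-lactone 3 (not isolated)
Conditions: NaNO2, 1 M aq. H2SO4, 0 °C → rt
Reagents that add atoms: water, O
Why: Diazotisation of the α-amino acid (deaminative hydroxylation) proceeds by carboxylate displacement of N2 with inversion to the α-lactone and opening by water with a second inversion, so the (S) centre that becomes C7 is retained.

Step 2
Reactants: 4 (S)-2-hydroxy-3-(4-hydroxyphenyl)propanoic acid
Product: 5 methyl (S)-2-hydroxy-3-(4-hydroxyphenyl)propanoate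
Conditions: MeOH, H2SO4 (cat.), reflux
Reagents that add atoms: methanol, CO
Why: Fischer esterification of the α-hydroxy acid, which does not touch the stereocentre.

Step 3
Reactants: 5 methyl (S)-2-hydroxy-3-(4-hydroxyphenyl)propanoate
Product: 6 methyl (S)-2-(TBSO)-3-[4-(TBSO)phenyl]propanoate
Conditions: TBSCl, imidazole, DMF, rt
Reagents that add atoms: tert-butyldimethylsilyl chloride, CC(C)(C)[Si](C)(C)Cl
Why: Standard silyl ether formation on the phenol and the secondary alcohol, with the ester inert.

Step 4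
Reactants: 6 methyl (S)-2-(TBSO)-3-[4-(TBSO)phenyl]propanoate
Product: 7 (S)-2-(TBSO)-3-[4-(TBSO)phenyl]propanal
Conditions: DIBAL-H, CH2Cl2, −78 °C; aq. Rochelle salt
Reagents that add atoms: none
Why: Partial reduction of an α-silyloxy ester with DIBAL-H at −78 °C should stop at the aldehyde, which is used at once so that the α-centre does not epimerise.

Step 5
Reactants: 7 (S)-2-(TBSO)-3-[4-(TBSO)phenyl]propanal; 8 allenyltributylstannane
Product: 9 (4R,5S)-5-(TBSO)-6-[4-(TBSO)phenyl]hex-1-yn-4-ol
Conditions: BF3·OEt2, CH2Cl2, −78 °C; aq. NaHCO3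
Reagents that add atoms: none
Why: Lewis acid-promoted SE2' addition of the allenylstannane gives the homopropargylic alcohol, and with monodentate BF3 and the bulky α-silyloxy group the Felkin–Anh (non-chelation) transition state should place the new hydroxyl anti to the silyloxy group, setting C6 as (R), with the minor syn epimer removed by chromatography.

Step 6
Reactants: 10 4-benzyloxy-3-methoxybenzaldehyde
Product: 11 (4-benzyloxy-3-methoxyphenyl)methanol
Conditions: NaBH4, MeOH, 0 °C
Reagents that add atoms: none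
Why: Borohydride reduction of the aromatic aldehyde to the benzylic alcohol, with the benzyl ether inert.

Step 7
Reactants: 11 (4-benzyloxy-3-methoxyphenyl)methanol
Product: 12 (4-benzyloxy-3-methoxyphenyl)methyl 2,2,2-trichloroacetimidate
Conditions: Cl3CCN, DBU (cat.), CH2Cl2, 0 °C
Reagents that add atoms: trichloroacetonitrile, N#CC(Cl)(Cl)Cl
Why: Base-catalysed addition of the alcohol to trichloroacetonitrile (trichloroacetimidate formation), the product being used without storage.

Step 8
Reactants: 9 (4R,5S)-5-(TBSO)-6-[4-(TBSO)phenyl]hex-1-yn-4-ol; 12 (4-benzyloxy-3-methoxyphenyl)methyl 2,2,2-trichloroacetimidate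
Product: 13 (4R,5S)-4-[(4-benzyloxy-3-methoxyphenyl)methoxy]-5-(TBSO)-6-[4-(TBSO)phenyl]hex-1-yne
Conditions: La(OTf)3 (cat.), toluene, rt
Reagents that add atoms: none
Why: Lewis acid-catalysed benzylation with the trichloroacetimidate goes through the stabilised dialkoxybenzyl cation under nearly neutral conditions, so the neighbouring silyl ether should not migrate, and C6 keeps its configuration because its C–O bond is not broken.

Step 9
Reactants: 13 (4R,5S)-4-[(4-benzyloxy-3-methoxyphenyl)methoxy]-5-(TBSO)-6-[4-(TBSO)phenyl]hex-1-yne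
Product: 14 (4R,5S)-4-[(4-benzyloxy-3-methoxyphenyl)methoxy]-5-(TBSO)-6-[4-(TBSO)phenyl]hex-1-en-2-yl acetate
Conditions: AcOH, [RuCl2(p-cymene)]2 (cat.), P(2-furyl)3 (cat.), Na2CO3 (cat.), toluene, 80 °C
Reagents that add atoms: acetic acid, CC(=O)O
Why: Ruthenium-catalysed Markovnikov addition of a carboxylic acid to a terminal alkyne (hydro-acyloxylation) gives the 2-acetoxy-1-alkene and leaves ethers and silyl ethers untouched.

Step 10
Reactants: 14 (4R,5S)-4-[(4-benzyloxy-3-methoxyphenyl)methoxy]-5-(TBSO)-6-[4-(TBSO)phenyl]hex-1-en-2-yl acetate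
Product: 16 (2S,6R)-2-(4-benzyloxy-3-methoxyphenyl)-6-{(1S)-1-(TBSO)-2-[4-(TBSO)phenyl]ethyl}oxan-4-one, via (E)-aryl oxocarbenium ion 15 (not isolated)
Conditions: DDQ, 2,6-dichloropyridine, 4 Å MS, 1,2-dichloroethane, 0 °C → rt
Reagents that add atoms: none
Why: DDQ forms a charge-transfer complex with the 3-methoxy-4-benzyloxyphenyl ring and removes hydride from the ether CH2 to give the (E)-aryl oxocarbenium ion 15, which the tethered enol acetate attacks through C3; after C–C bond formation the acetyl group is lost and the C4 ketone results directly. The closest known reaction type is the DDQ-mediated oxidative C–H cleavage of alkoxybenzyl ethers with enol acetate trapping, which gives cis-2,6-disubstituted tetrahydropyran-4-ones. The ring (O1, C2, C3, C4, C5, C6) closes in a 6-endo-trig mode by forming C2–C3. The new stereocentre C2 is controlled by the existing C6 centre: in the chair transition state the C6 side chain and the aryl group of the (E)-oxocarbenium ion are both equatorial, so C2 should form as (S), cis to C6. The step needs site selectivity for the guaiacylmethyl C–H bond, which is the only C–H that is both α to an ether oxygen and attached to a dialkoxyarene, whereas C8 has no α-oxygen and sits on a less electron-rich silyloxyarene and the O-benzyl CH2 carries an unactivated phenyl ring. 2,6-Dichloropyridine and molecular sieves suppress acid- and water-mediated cleavage of the ether, and the ketone in the product deactivates the C2–H bond against a second oxidation.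

Step 11
Reactants: 16 (2S,6R)-2-(4-benzyloxy-3-methoxyphenyl)-6-{(1S)-1-(TBSO)-2-[4-(TBSO)phenyl]ethyl}oxan-4-one
Product: 17 (2S,6R)-2-(4-benzyloxy-3-methoxyphenyl)-6-[(1S)-1-hydroxy-2-(4-hydroxyphenyl)ethyl]oxan-4-one
Conditions: TBAF, AcOH, THF, 0 °C → rt
Reagents that add atoms: none
Why: Fluoride-mediated desilylation buffered with acetic acid should remove the aryl and the hindered secondary silyl ether while keeping the medium too weakly basic to open the β-alkoxy ketone by retro-oxa-Michael reaction.

Step 12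
Reactants: 17 (2S,6R)-2-(4-benzyloxy-3-methoxyphenyl)-6-[(1S)-1-hydroxy-2-(4-hydroxyphenyl)ethyl]oxan-4-one
Product: 18 (2S,6R)-2-(4-hydroxy-3-methoxyphenyl)-6-[(1S)-1-hydroxy-2-(4-hydroxyphenyl)ethyl]oxan-4-one
Conditions: H2 (1 atm), Pd/C, EtOAc, rt
Reagents that add atoms: none
Why: Hydrogenolysis of the aryl benzyl ether over Pd/C at ambient pressure is expected to be faster than cleavage of the cyclic benzylic C2–O1 bond or reduction of the ketone, so the reaction is stopped after uptake of one equivalent of hydrogen.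

**Compound list**

1 | L-tyrosine | N[C@@H](Cc1ccc(O)cc1)C(=O)O | starting material
2 | (S)-2-diazonio-3-(4-hydroxyphenyl)propanoate | N#[N+][C@@H](Cc1ccc(O)cc1)C(=O)[O-] | intermediate
3 | (R)-3-(4-hydroxybenzyl)oxiran-2-one | O=C1O[C@@H]1Cc1ccc(O)cc1 | intermediate
4 | (S)-2-hydroxy-3-(4-hydroxyphenyl)propanoic acid | OC(=O)[C@@H](O)Cc1ccc(O)cc1 | intermediate
5 | methyl (S)-2-hydroxy-3-(4-hydroxyphenyl)propanoate | COC(=O)[C@@H](O)Cc1ccc(O)cc1 | intermediate
6 | methyl (S)-2-(tert-butyldimethylsilyloxy)-3-[4-(tert-butyldimethylsilyloxy)phenyl]propanoate | COC(=O)[C@@H](O[Si](C)(C)C(C)(C)C)Cc1ccc(O[Si](C)(C)C(C)(C)C)cc1 | intermediate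
7 | (S)-2-(tert-butyldimethylsilyloxy)-3-[4-(tert-butyldimethylsilyloxy)phenyl]propanal | O=C[C@@H](O[Si](C)(C)C(C)(C)C)Cc1ccc(O[Si](C)(C)C(C)(C)C)cc1 | intermediate
8 | allenyltributylstannane | C=C=C[Sn](CCCC)(CCCC)CCCC | starting material
9 | (4R,5S)-5-(tert-butyldimethylsilyloxy)-6-[4-(tert-butyldimethylsilyloxy)phenyl]hex-1-yn-4-ol | C#CC[C@@H](O)[C@@H](O[Si](C)(C)C(C)(C)C)Cc1ccc(O[Si](C)(C)C(C)(C)C)cc1 | intermediate
10 | 4-benzyloxy-3-methoxybenzaldehyde | COc1cc(C=O)ccc1OCc1ccccc1 | starting material
11 | (4-benzyloxy-3-methoxyphenyl)methanol | COc1cc(CO)ccc1OCc1ccccc1 | intermediate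
12 | (4-benzyloxy-3-methoxyphenyl)methyl 2,2,2-trichloroacetimidate | COc1cc(COC(=N)C(Cl)(Cl)Cl)ccc1OCc1ccccc1 | intermediate
13 | (4R,5S)-4-[(4-benzyloxy-3-methoxyphenyl)methoxy]-5-(tert-butyldimethylsilyloxy)-6-[4-(tert-butyldimethylsilyloxy)phenyl]hex-1-yne | C#CC[C@@H](OCc1ccc(OCc2ccccc2)c(OC)c1)[C@@H](O[Si](C)(C)C(C)(C)C)Cc1ccc(O[Si](C)(C)C(C)(C)C)cc1 | intermediate
14 | (4R,5S)-4-[(4-benzyloxy-3-methoxyphenyl)methoxy]-5-(tert-butyldimethylsilyloxy)-6-[4-(tert-butyldimethylsilyloxy)phenyl]hex-1-en-2-yl acetate | COc1cc(CO[C@H](CC(OC(C)=O)=C)[C@@H](O[Si](C)(C)C(C)(C)C)Cc2ccc(O[Si](C)(C)C(C)(C)C)cc2)ccc1OCc1ccccc1 | intermediate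
15 | (E)-aryl oxocarbenium ion from 14 (O1=C2 cation) | COc1cc(/C=[O+]/[C@H](CC(OC(C)=O)=C)[C@@H](O[Si](C)(C)C(C)(C)C)Cc2ccc(O[Si](C)(C)C(C)(C)C)cc2)ccc1OCc1ccccc1 | intermediate
16 | (2S,6R)-2-(4-benzyloxy-3-methoxyphenyl)-6-{(1S)-1-(tert-butyldimethylsilyloxy)-2-[4-(tert-butyldimethylsilyloxy)phenyl]ethyl}oxan-4-one | COc1cc([C@@H]2CC(=O)C[C@H]([C@@H](O[Si](C)(C)C(C)(C)C)Cc3ccc(O[Si](C)(C)C(C)(C)C)cc3)O2)ccc1OCc1ccccc1 | intermediate
17 | (2S,6R)-2-(4-benzyloxy-3-methoxyphenyl)-6-[(1S)-1-hydroxy-2-(4-hydroxyphenyl)ethyl]oxan-4-one | COc1cc([C@@H]2CC(=O)C[C@H]([C@@H](O)Cc3ccc(O)cc3)O2)ccc1OCc1ccccc1 | intermediate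
18 | (2S,6R)-2-(4-hydroxy-3-methoxyphenyl)-6-[(1S)-1-hydroxy-2-(4-hydroxyphenyl)ethyl]oxan-4-one | COc1cc([C@@H]2CC(=O)C[C@H]([C@@H](O)Cc3ccc(O)cc3)O2)ccc1O | target

**Step count**

Total: 12 steps. Longest linear sequence: 10 steps (steps 1–5 and 8–12).

**Steps most likely to fail**

Step 10. The electron-withdrawing C7 silyloxy group may slow hydride abstraction. Cleavage of the benzylic ether by adventitious water, or a second oxidation of the product at C2, could then compete with ring closure. The fallback forms O1–C2 last by oxa-Michael addition instead of forming C2–C3; it sets out from aldehydes 7 and 10 and comes back at 16. Claisen–Schmidt condensation of 10 with acetone (aq. NaOH) gives (E)-4-(4-benzyloxy-3-methoxyphenyl)but-3-en-2-one F1. TMSOTf and Et3N in CH2Cl2 convert it into trimethyl{[(3E)-4-(4-benzyloxy-3-methoxyphenyl)buta-1,3-dien-2-yl]oxy}silane F2. Mukaiyama aldol addition of F2 to 7 (BF3·OEt2, CH2Cl2, −78 °C; Felkin, anti) should give (1E,5R,6S)-1-(4-benzyloxy-3-methoxyphenyl)-6-(tert-butyldimethylsilyloxy)-7-[4-(tert-butyldimethylsilyloxy)phenyl]-5-hydroxyhept-1-en-3-one F3. Amberlyst-15 in CH2Cl2 then brings about 6-endo-trig oxa-Michael addition under thermodynamic control to the cis-2,6-pyranone 16.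

Step 5. Facial selectivity may be poor in the open transition state with a small nucleophile, giving much of the syn epimer, and the aldehyde may partly epimerise under the Lewis acid. The fallback replaces substrate control by matched catalyst control; it sets out from 7 and comes back at 9 with no new compound. Allenylboronic acid pinacol ester is added to 7 in toluene at 0 °C over 4 Å MS with a catalytic BINOL-derived phosphoric acid. The catalyst is (R)-3,3'-bis(2,4,6-triisopropylphenyl)-1,1'-binaphthyl-2,2'-diyl hydrogen phosphate, the enantiomer expected to direct addition to the Re face of the aldehyde; this is the Felkin face of 7 and the face that gives (R) at C6. A closed six-membered boron transition state under catalyst control then reinforces the substrate preference.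

Step 8. Etherification of the hindered C6 alcohol may be slow, so that the imidate is consumed by rearrangement to the N-benzyl trichloroacetamide or by self-alkylation, or a silyl group is lost to the acid. The fallback is a reductive etherification; it sets out from 9 and comes back at 13. TMSCl and Et3N in CH2Cl2 give (4R,5S)-5-(tert-butyldimethylsilyloxy)-6-[4-(tert-butyldimethylsilyloxy)phenyl]-4-(trimethylsilyloxy)hex-1-yne F4. Treatment of F4 with aldehyde 10, Et3SiH and catalytic TMSOTf in CH2Cl2 at −78 °C forms the mixed oxocarbenium ion, which the silane reduces to ether 13.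

Further compounds
F1 | step 10 | (E)-4-(4-benzyloxy-3-methoxyphenyl)but-3-en-2-one | CC(=O)/C=C/c1ccc(OCc2ccccc2)c(OC)c1
F2 | step 10 | trimethyl{[(3E)-4-(4-benzyloxy-3-methoxyphenyl)buta-1,3-dien-2-yl]oxy}silane | C=C(O[Si](C)(C)C)/C=C/c1ccc(OCc2ccccc2)c(OC)c1
F3 | step 10 | (1E,5R,6S)-1-(4-benzyloxy-3-methoxyphenyl)-6-(tert-butyldimethylsilyloxy)-7-[4-(tert-butyldimethylsilyloxy)phenyl]-5-hydroxyhept-1-en-3-one | O=C(/C=C/c1ccc(OCc2ccccc2)c(OC)c1)C[C@@H](O)[C@@H](O[Si](C)(C)C(C)(C)C)Cc1ccc(O[Si](C)(C)C(C)(C)C)cc1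
F0 | step 5 | none | none
F4 | step 8 | (4R,5S)-5-(tert-butyldimethylsilyloxy)-6-[4-(tert-butyldimethylsilyloxy)phenyl]-4-(trimethylsilyloxy)hex-1-yne | C#CC[C@@H](O[Si](C)(C)C)[C@@H](O[Si](C)(C)C(C)(C)C)Cc1ccc(O[Si](C)(C)C(C)(C)C)cc1
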